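## Structural features

Glyinflanin D (17) is a dibenzoylmethane: a propane-1,3-dione chain joins C6 of two 2,2-dimethyl-2H-chromene units. Ring A carries nothing else on its benzene ring. Ring B carries a hydroxyl at C7, ortho to the acyl group and hydrogen-bonded to it, and its pyran ring is fused in the linear sense (O1 para to the acyl carbon, C4a meta to it). There is no stereocentre; the only stereo-elements are the two C3=C4 double bonds, which are cis because they lie in six-membered rings. The fragile points are the tertiary allylic aryl ether bonds O1–C2 and the styrene-type C3=C4 bonds (acid), the β-diketone (nucleophilic base and organometallics, unless enolised), and the ortho-hydroxy diketone of ring B, which strong acid closes to a chromone. The real difficulty is twofold: to obtain the linear and not the angular fusion of ring B, and to install two acid-sensitive chromenes in a molecule that also holds the diketone. The key step exploits that C2 of ring A and C2 of ring B are each a quaternary carbon bonded to O1, to two identical methyl groups and to the cis C3=C4 bond: this is a coumarin lactone carbonyl that has taken up two methyl nucleophiles, so both pyran rings can travel as robust coumarins until the end.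

## Logic of the disconnections

17 ⇒ 15. The two O1–C2 bonds (ring A and ring B) are cut and the C7 hydroxyl is masked as a methoxymethyl ether. These bonds are the most labile in 17 and form readily from a phenol and a cis-placed tertiary allylic alcohol under mild acid. The cut removes both acid-sensitive rings and leaves an open-chain bis-phenol. The forward step must close both rings (through 16) and free the C7 hydroxyl in one mildly acidic operation that stops short of cyclodehydrating the ortho-hydroxy diketone.

15 ⇒ 12 + 13. The four C2–CH3 bonds are cut, so four molecules of 13 are built into 15, two at each former lactone carbon. Each C2 bears an oxygen and two identical methyl groups, the signature of an ester carbonyl after double addition, and the neighbouring cis alkene is the one held in a coumarin. The cut makes four C–C bonds the work of one operation and turns two fragile rings into two lactones that survive the assembly of the diketone. The forward step demands 1,2-attack of 13 on both lactone carbonyls while the diketone, as chelate 14, stays untouched; a fifth molecule of 13 is spent on forming that chelate. It also demands an ether at the C7 oxygen: a phenoxide there is conjugated with the ring B lactone carbonyl and would deactivate it.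

12 ⇒ 5 + 10. The bond between the central CH2 and the carbonyl carbon on ring A is cut. This puts the nucleophilic methyl ketone on ring B, where it is inherited from 1, and the acyl donor on ring A, and it divides 12 into two coumarins of similar size. A coumarin lactone is an aryl ester and a better acylating agent than a methyl benzoate, so the forward step cannot safely be an alkoxide-mediated condensation with 8. It needs the preformed enolate 11 and the far more reactive 10 at low temperature.

10 ⇒ 9 ⇒ 8 ⇒ 6. After two functional-group changes at the C6 carboxyl, the C3=C4 bond and the lactone O–C2 bond of the ring A coumarin are cut, leading to a salicylaldehyde and a stabilised two-carbon ylide. The gain is a commercial, correctly substituted benzene. The demand is heat, so that the E alkene 7 first formed isomerises and lactonises.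

5 ⇒ 4 ⇒ 1 + 2. Removal of the acetal gives 4, in which the C4–C4a and O1–C2 bonds of the ring B coumarin are cut. This Pechmann-type cut leads to a resorcinol ketone and a three-carbon acid equivalent (3, generated from 2), and it is where the linear fusion of ring B is decided. The forward step must substitute 1 at C5, para to the chelated hydroxyl, and not at C3 between the two oxygens.

## Other disconnections considered

Alternative 1: The cut goes through the benzene ring of ring B at C4a–C5 and C6–C7. Forward, the dioxygenated diene A2 (a silyl ketene acetal on a 2,2-dimethyl-dihydropyran) would add the alkynone A3 in a Diels–Alder reaction, C4a joining the unsubstituted alkyne carbon and C7 the acyl-bearing one. Loss of the methoxy and silyl groups would aromatise the adduct to the chroman ketone A1.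
- In favour: both oxygen donors of A2 polarise the diene in the same sense, so the acetyl group should land at C6 next to the C7 hydroxyl with no angular isomer possible. On regiochemical certainty this alternative is the better plan, because the chosen route relies on the site selectivity of an electrophilic substitution in step 1.
- Against: A1 is at the chroman oxidation level, so C3–C4 must still be dehydrogenated beside a free phenol and an enolisable ketone. A2 is hydrolytically fragile and needs several steps itself. Only ring B is addressed.
- Comparison: mechanistically it exchanges an organometallic addition with a chemoselectivity question for a pericyclic step with an oxidation-state problem afterwards. In step economy it should be clearly longer than the chosen plan, which sets both pyran rings in one key operation.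

Alternative 2: The cuts are C4–C4a and O1–C2 in both pyran rings, leading to the bis(1,1-dimethylpropargyl) ether A5. On heating, each aryl propargyl ether should pass through a [3,3] shift, a 1,5-hydrogen shift and an oxa-6π electrocyclisation to give the bis-chromene A4. The iodine at C8 of ring B blocks the position between the two oxygens, which would otherwise react and give the angular isomer, and it is removed reductively afterwards.
- In favour: the ring-forming step is neutral and thermal, brings no nucleophile near the diketone and needs no protecting group on the chelated C7 hydroxyl. On mechanism and functional-group tolerance of the ring-forming step it is the better plan, and in step count it is about equal.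
- Against: two steps are spent on introducing and removing iodine. O-alkylation of a phenol flanked by iodine with a tertiary propargylic electrophile is demanding. The final deiodination must spare two styrene-type double bonds and the diketone.
- Comparison: structurally the chosen plan needs no blocking atom, because linear fusion is fixed when the coumarin is made, and it builds the quaternary C2 centres from methyl nucleophiles and not from a hindered tertiary ether.

Alternative 3: The cut goes through the benzene ring of ring A at C4a–C5 and C6–C7. Forward, the pyrano-fused 2-pyrone A7 would add the propiolate A8 across C3 and C6 of the pyrone, and decarboxylative cycloreversion would give the chromene ester A6. The ring oxygens of A7 should direct the ester to C6.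
- In favour: the cycloreversion makes the step irreversible and no protecting group is involved. A6 is an ester on a base-stable chromene, so a classical alkoxide-mediated Claisen condensation could be used. On that point it is better than the chosen plan, which must go through 10 to spare the lactones.
- Against: it answers only the easy half, since ring A has no regiochemical problem. The 4-alkoxy-2-pyrone is an electron-rich, sluggish diene that needs high temperature, at which the 2H-pyran ring of A7 can open reversibly. Ring B and its linear fusion remain unsolved.
- Comparison: it would require a separate ring B synthesis and a protection–deprotection pair, so it should be longer. The chosen plan treats both rings by one mechanism in one flask.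

Key step: step 7

Remark on the chemistry: all 1,3-diketones are drawn in the diketo form although they should exist mainly as chelated enols. In 12 and 15 the oxygen that carries the MOM group becomes the C7 hydroxyl of ring B, and the lactone ring oxygens become O1 of ring A and ring B.

## Route

Step 1
Reactants: 1 2,4-dihydroxyacetophenone; 2 DL-malic acid
Product: 4 6-acetyl-7-hydroxy-2H-chromen-2-one, via 3-oxopropanoic acid 3 (not isolated)
Conditions: conc. H2SO4, 100–110 °C; then ice–water
Reagents that add atoms: none
Why: Pechmann condensation in its malic acid variant: 2 loses carbon monoxide and water to give 3, which substitutes 1 at C5 (para to the chelated hydroxyl, ortho to the free one, and less hindered than C3) and lactonises onto the C4 hydroxyl, which fixes the linear fusion of ring B.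

Step 2
Reactants: 4 6-acetyl-7-hydroxy-2H-chromen-2-one
Product: 5 6-acetyl-7-(methoxymethoxy)-2H-chromen-2-one
Conditions: MOMCl, i-Pr2NEt, CH2Cl2–DMF, 0 °C → rt
Reagents that add atoms: chloromethyl methyl ether, COCCl
Why: O-alkylation of the acidic chelated phenol to a MOM acetal; the amine base does not touch the lactone, and the ether is needed so that no phenoxide interferes in steps 6 and 7.

Step 3
Reactants: 6 methyl 3-formyl-4-hydroxybenzoate
Product: 8 methyl 2-oxo-2H-chromene-6-carboxylate, via E-hydroxycinnamate diester 7 (not isolated)
Conditions: Ph3P=CHCO2Et, PhNEt2, reflux (ca. 215 °C)
Reagents that add atoms: ethyl (triphenylphosphoranylidene)acetate, CCOC(=O)C=P(c1ccccc1)(c1ccccc1)c1ccccc1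
Why: Wittig olefination with a stabilised ylide, then thermal E-to-Z isomerisation and lactonisation onto the ortho phenol with loss of ethanol, the standard conversion of a salicylaldehyde into a coumarin; the remote methyl benzoate takes no part.

Step 4
Reactants: 8 methyl 2-oxo-2H-chromene-6-carboxylate
Product: 9 2-oxo-2H-chromene-6-carboxylic acid
Conditions: 6 M aq. HCl, AcOH, reflux
Reagents that add atoms: water, O
Why: Acid-catalysed ester hydrolysis; acid is preferred to hydroxide because the coumarin ring is inert to it, whereas base would open the lactone and risk Z-to-E isomerisation of the resulting cinnamate.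

Step 5
Reactants: 9 2-oxo-2H-chromene-6-carboxylic acid
Product: 10 2-oxo-2H-chromene-6-carbonyl chloride
Conditions: SOCl2, DMF (cat.), toluene, 80 °C; evaporate, use crude
Reagents that add atoms: thionyl chloride, O=S(Cl)Cl
Why: Standard acid chloride formation through the chlorosulfite; the lactone and its double bond are inert to the reagent.

Step 6
Reactants: 5 6-acetyl-7-(methoxymethoxy)-2H-chromen-2-one; 10 2-oxo-2H-chromene-6-carbonyl chloride
Product: 12 1-[7-(methoxymethoxy)-2-oxo-2H-chromen-6-yl]-3-(2-oxo-2H-chromen-6-yl)propane-1,3-dione, via lithium enolate 11 (not isolated)
Conditions: LiN(SiMe3)2 (2.2 equiv), THF, −78 °C; then 10 in THF, −78 → 0 °C; aq. NH4Cl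
Reagents that add atoms: none
Why: Claisen-type C-acylation of a preformed lithium enolate with an acid chloride; the second equivalent of base deprotonates the diketone as it forms and prevents a second acylation. The acid chloride reacts at −78 °C, where neither the enolate nor the amide base should attack a lactone carbonyl, a guarantee that a methyl ester with alkoxide at higher temperature would not offer.

Step 7
Reactants: 12 1-[7-(methoxymethoxy)-2-oxo-2H-chromen-6-yl]-3-(2-oxo-2H-chromen-6-yl)propane-1,3-dione; 13 methylmagnesium bromide (four equivalents are incorporated)
Product: 15 1-[4-hydroxy-5-[(Z)-3-hydroxy-3-methylbut-1-enyl]-2-(methoxymethoxy)phenyl]-3-[4-hydroxy-3-[(Z)-3-hydroxy-3-methylbut-1-enyl]phenyl]propane-1,3-dione, via bromomagnesium diketonate 14 (not isolated)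
Conditions: MeMgBr (1.1 equiv), THF, −40 °C; then MeMgBr (9 equiv), 0 °C → rt; cold sat. aq. NH4Cl; crude product used directly
Reagents that add atoms: methylmagnesium bromide (three further equivalents beside reactant 13), C[Mg]Br.C[Mg]Br.C[Mg]Br
Why: Exhaustive Grignard addition to two lactones, in which four molecules of 13 are built into the product (two per lactone) and a fifth is spent on the diketone. That first equivalent deprotonates the enolised diketone to the chelated diketonate 14, a vinylogous carboxylate whose carbonyl carbons are far poorer electrophiles than the two aryl-ester carbonyls. Each lactone then takes one methyl at C2, the magnesium hemiketalate opens to a Z aryl enone with release of the C8a phenoxide, and a second methyl adds 1,2 to that ketone to give the tertiary alkoxide; four C2–CH3 bonds form, both pyranone rings open and no ring is closed. The closest known reaction type is the conversion of simple and 7-alkoxy coumarins into 2-(3-hydroxy-3-methylbut-1-enyl)phenols with excess methyl Grignard reagent. No stereocentre is created; the Z geometry of both alkenes is inherited from the cis C3=C4 bond of the lactone ring and is not touched. The step needs chemoselectivity for the lactones over the diketone, secured by the anionic chelate and by staying at or below room temperature. It also needs 1,2- over 1,4-selectivity, favoured by the hard methylmagnesium reagent, by the ortho phenoxide that holds magnesium at the enone oxygen after ring opening, and by the 7-alkoxy donor that tempers C4 of ring B. The MOM ether is essential: a free C7 phenoxide would be conjugated with the ring B lactone carbonyl and would shut down addition there.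

Step 8
Reactants: 15 1-[4-hydroxy-5-[(Z)-3-hydroxy-3-methylbut-1-enyl]-2-(methoxymethoxy)phenyl]-3-[4-hydroxy-3-[(Z)-3-hydroxy-3-methylbut-1-enyl]phenyl]propane-1,3-dione
Product: 17 glyinflanin D (1-(2,2-dimethyl-2H-chromen-6-yl)-3-(7-hydroxy-2,2-dimethyl-2H-chromen-6-yl)propane-1,3-dione), via MOM-protected bis-chromene 16 (not isolated)
Conditions: 3 M aq. HCl–MeOH (1:9), THF, rt
Reagents that add atoms: none
Why: Acid-catalysed cyclodehydration: each tertiary allylic alcohol ionises to an allyl cation (an ortho-quinone methide in its other resonance form) that the neighbouring phenol oxygen captures, forming O1–C2 of ring A and ring B. The same acid then cleaves the MOM acetal, activated by the ortho carbonyl, by transacetalisation to methanol; the acid is kept dilute and at room temperature so that the ortho-hydroxy diketone should not close to a chromone.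

## Compound list

1 | 2,4-dihydroxyacetophenone, 1-(2,4-dihydroxyphenyl)ethanone | CC(=O)c1ccc(O)cc1O | starting material
2 | DL-malic acid, racemic 2-hydroxybutanedioic acid | OC(=O)CC(O)C(=O)O | starting material
3 | 3-oxopropanoic acid (formed in the flask in step 1) | O=CCC(=O)O | intermediate
4 | 6-acetyl-7-hydroxy-2H-chromen-2-one | CC(=O)c1cc2C=CC(=O)Oc2cc1O | intermediate
5 | 6-acetyl-7-(methoxymethoxy)-2H-chromen-2-one | CC(=O)c1cc2C=CC(=O)Oc2cc1OCOC | intermediate
6 | methyl 3-formyl-4-hydroxybenzoate | COC(=O)c1ccc(O)c(C=O)c1 | starting material
7 | methyl 3-[(E)-3-ethoxy-3-oxoprop-1-enyl]-4-hydroxybenzoate (formed in the flask in step 3) | CCOC(=O)/C=C/c1cc(ccc1O)C(=O)OC | intermediate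
8 | methyl 2-oxo-2H-chromene-6-carboxylate | COC(=O)c1ccc2OC(=O)C=Cc2c1 | intermediate
9 | 2-oxo-2H-chromene-6-carboxylic acid | OC(=O)c1ccc2OC(=O)C=Cc2c1 | intermediate
10 | 2-oxo-2H-chromene-6-carbonyl chloride | ClC(=O)c1ccc2OC(=O)C=Cc2c1 | intermediate
11 | lithium 1-[7-(methoxymethoxy)-2-oxo-2H-chromen-6-yl]ethenolate (formed in the flask in step 6) | [Li]OC(=C)c1cc2C=CC(=O)Oc2cc1OCOC | intermediate
12 | 1-[7-(methoxymethoxy)-2-oxo-2H-chromen-6-yl]-3-(2-oxo-2H-chromen-6-yl)propane-1,3-dione | COCOc1cc2OC(=O)C=Cc2cc1C(=O)CC(=O)c1ccc2OC(=O)C=Cc2c1 | intermediate
13 | methylmagnesium bromide | C[Mg]Br | starting material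
14 | bromomagnesium (Z)-3-[7-(methoxymethoxy)-2-oxo-2H-chromen-6-yl]-3-oxo-1-(2-oxo-2H-chromen-6-yl)prop-1-en-1-olate, the chelated diketonate of 12 (formed in the flask in step 7) | COCOc1cc2OC(=O)C=Cc2cc1C(=O)/C=C(\O[Mg]Br)c1ccc2OC(=O)C=Cc2c1 | intermediate
15 | 1-[4-hydroxy-5-[(Z)-3-hydroxy-3-methylbut-1-enyl]-2-(methoxymethoxy)phenyl]-3-[4-hydroxy-3-[(Z)-3-hydroxy-3-methylbut-1-enyl]phenyl]propane-1,3-dione | COCOc1cc(O)c(/C=C\C(C)(C)O)cc1C(=O)CC(=O)c1ccc(O)c(/C=C\C(C)(C)O)c1 | intermediate
16 | 1-(2,2-dimethyl-2H-chromen-6-yl)-3-[7-(methoxymethoxy)-2,2-dimethyl-2H-chromen-6-yl]propane-1,3-dione (formed in the flask in step 8) | COCOc1cc2OC(C)(C)C=Cc2cc1C(=O)CC(=O)c1ccc2OC(C)(C)C=Cc2c1 | intermediate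
17 | glyinflanin D, 1-(2,2-dimethyl-2H-chromen-6-yl)-3-(7-hydroxy-2,2-dimethyl-2H-chromen-6-yl)propane-1,3-dione | CC1(C)C=Cc2cc(C(=O)CC(=O)c3cc4c(cc3O)OC(C)(C)C=C4)ccc2O1 | target

## Step count and risks

Total: 8 steps. Longest linear sequence: 6 steps (steps 3, 4, 5, 6, 7, 8, from 6 to 17); the other branch (steps 1, 2) joins at step 6.

Step 7 (key step). The most likely failure is methyl addition to the diketonate, because the deactivated ring B lactone may need a large excess of reagent and long exposure, together with conjugate addition at C4 of ring A. Within the same approach, LaCl3·2LiCl or anhydrous CeCl3 added after the diketonate has formed should sharpen 1,2-addition. The fallback introduces the methyl groups before the diketone exists, each coumarin being treated while its other carbonyl is in a form inert to Grignard reagents; it sets out from 9 and from 5 and comes back to the route at 17. From 9, excess 13 (the carboxylate salt does not react) and acidic work-up should give 2,2-dimethyl-2H-chromene-6-carboxylic acid F1, and oxalyl chloride with catalytic DMF in CH2Cl2 at 0 °C its chloride, 2,2-dimethyl-2H-chromene-6-carbonyl chloride F2. From 5, enolate 11 is trapped with TBSCl in THF–DMPU as tert-butyl-[1-[7-(methoxymethoxy)-2-oxo-2H-chromen-6-yl]ethenoxy]dimethylsilane F3, and excess 13 followed by aqueous methanolic HCl should then close the ring and unmask ketone and phenol to give 1-(7-hydroxy-2,2-dimethyl-2H-chromen-6-yl)ethanone F4. The dianion of F4 (LiN(SiMe3)2, 3 equiv, THF, −78 °C) is acylated with F2; C-acylation, or O-acylation followed by Baker–Venkataraman shift under the excess base, both lead to 17, where the route is rejoined with no acid treatment after the diketone is in place.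

Step 6. The most likely failure is O-acylation of the enolate (enol ester, then over-acylation), or attack of the enolate on a lactone carbonyl if the mixture warms before acylation is complete. The fallback is an aldol–oxidation sequence that sets out from 10 and 5 and returns to the route at 12. From 10, LiAlH(Ot-Bu)3 in THF at −78 °C should give 2-oxo-2H-chromene-6-carbaldehyde F5. Enolate 11 (from 5) adds to F5 at −78 °C to give racemic 3-hydroxy-1-[7-(methoxymethoxy)-2-oxo-2H-chromen-6-yl]-3-(2-oxo-2H-chromen-6-yl)propan-1-one F6, and oxidation with Dess–Martin periodinane returns to 12.

Step 1. The most likely failure is sluggish substitution of the acyl-deactivated ring in hot sulfuric acid, with sulfonation or charring, or attack at C3 leading to angular fusion. The fallback builds the ring from a halide; it sets out from 1 and returns to the route at 4. From 1, ICl in AcOH should iodinate para to the chelated hydroxyl to give 1-(2,4-dihydroxy-5-iodophenyl)ethanone F7. A Heck reaction with ethyl acrylate (Pd(OAc)2, Et3N, DMF, 90 °C) gives ethyl (E)-3-(5-acetyl-2,4-dihydroxyphenyl)prop-2-enoate F8, and heating in PhNEt2 as in step 3 isomerises and lactonises it to 4.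

Step 8. The most likely failure is chromone-forming cyclodehydration of the liberated ortho-hydroxy diketone, or addition of methanol across the electron-rich C3=C4 bond of ring B, during the longer acid exposure that the acetal cleavage needs. The fallback separates the two events and removes the acetal without protic acid; it sets out from 15 and returns to the route at 17. From 15, pyridinium p-toluenesulfonate in CH2Cl2 closes both rings to 16, which is now isolated. ZnBr2 with propane-1-thiol in CH2Cl2 at 0 °C then cleaves the MOM ether by thiol capture of the Lewis acid-activated acetal, returning to 17. Both compounds on this path already stand in the compound list, so the fallback adds no new structure (entry F0).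

## Further compounds

F1 | step 7 | 2,2-dimethyl-2H-chromene-6-carboxylic acid | CC1(C)C=Cc2cc(ccc2O1)C(=O)O
F2 | step 7 | 2,2-dimethyl-2H-chromene-6-carbonyl chloride | CC1(C)C=Cc2cc(ccc2O1)C(=O)Cl
F3 | step 7 | tert-butyl-[1-[7-(methoxymethoxy)-2-oxo-2H-chromen-6-yl]ethenoxy]dimethylsilane | C=C(O[Si](C)(C)C(C)(C)C)c1cc2C=CC(=O)Oc2cc1OCOC
F4 | step 7 | 1-(7-hydroxy-2,2-dimethyl-2H-chromen-6-yl)ethanone | CC(=O)c1cc2C=CC(C)(C)Oc2cc1O
F5 | step 6 | 2-oxo-2H-chromene-6-carbaldehyde | O=Cc1ccc2OC(=O)C=Cc2c1
F6 | step 6 | racemic 3-hydroxy-1-[7-(methoxymethoxy)-2-oxo-2H-chromen-6-yl]-3-(2-oxo-2H-chromen-6-yl)propan-1-one | COCOc1cc2OC(=O)C=Cc2cc1C(=O)CC(O)c1ccc2OC(=O)C=Cc2c1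
F7 | step 1 | 1-(2,4-dihydroxy-5-iodophenyl)ethanone | CC(=O)c1cc(I)c(O)cc1O
F8 | step 1 | ethyl (E)-3-(5-acetyl-2,4-dihydroxyphenyl)prop-2-enoate | CCOC(=O)/C=C/c1cc(C(C)=O)c(O)cc1O
F0 | step 8 | none | none
A1 | alternative 1 | 1-(7-hydroxy-2,2-dimethylchroman-6-yl)ethanone | CC(=O)c1cc2CCC(C)(C)Oc2cc1O
A2 | alternative 1 | [(E)-2-(2,2-dimethyl-3,4-dihydro-2H-pyran-6-yl)-1-methoxyethenoxy]trimethylsilane (either alkene geometry would serve) | CO/C(O[Si](C)(C)C)=C\C1=CCCC(C)(C)O1
A3 | alternative 1 | but-3-yn-2-one | CC(=O)C#C
A4 | alternative 2 | 1-(2,2-dimethyl-2H-chromen-6-yl)-3-(7-hydroxy-8-iodo-2,2-dimethyl-2H-chromen-6-yl)propane-1,3-dione | CC1(C)C=Cc2cc(C(=O)CC(=O)c3cc4C=CC(C)(C)Oc4c(I)c3O)ccc2O1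
A5 | alternative 2 | 1-[2-hydroxy-3-iodo-4-(2-methylbut-3-yn-2-yloxy)phenyl]-3-[4-(2-methylbut-3-yn-2-yloxy)phenyl]propane-1,3-dione | C#CC(C)(C)Oc1ccc(cc1)C(=O)CC(=O)c1ccc(OC(C)(C)C#C)c(I)c1O
A6 | alternative 3 | methyl 2,2-dimethyl-2H-chromene-6-carboxylate | COC(=O)c1ccc2OC(C)(C)C=Cc2c1
A7 | alternative 3 | 2,2-dimethyl-2H,5H-pyrano[4,3-b]pyran-5-one | CC1(C)C=CC2=C(O1)C=COC2=O
A8 | alternative 3 | methyl propiolate | COC(=O)C#C
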